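The route rests on disconnecting C1–C10 of ring A while tying the C20 oxygen to C3. Quaternary C10 bears the C20 formyl group inside a γ,δ-unsaturated aldehyde, C20(=O)–C10–C1–C2=C3, which is the retron of a Claisen rearrangement. Heating the 2-vinyl-3,4-dihydro-2H-pyran 28 (enol ether C10=C20–O–C3, vinyl C2=C1 on C3, fused to rings B, C and D) should form the C1–C10 bond, close carbocyclic ring A, set C10 and free the aldehyde in one operation. Pyran 28 is cut out of a cyclohexenol by a single ozonolysis that also unmasks the 16-ketone.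

Key step: step 18

Remark: gibberellane numbering is used for all intermediates and the target is drawn as its open 20-aldehyde (it can close reversibly to the 19,20-lactol); the vinyl group of 28 is on the pyran face syn to H5, as the rearrangement requires, and O13 is carried as a tert-butyldimethylsilyl ether and C19 as a 2-(trimethylsilyl)ethyl ester so that both survive the sequence and fall to fluoride at the end.

Step 1
Reactants: 1 pent-4-enal; 2 but-3-en-2-one
Product: 3 (2S)-5-oxo-2-(prop-2-en-1-yl)hexanal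
Conditions: (S)-α,α-diphenylprolinol trimethylsilyl ether (10 mol%), ethyl 3,4-dihydroxybenzoate (20 mol%), neat, 4 °C
Reagents that add atoms: none
Why: Organocatalytic Michael addition through the (E)-enamine of 1, whose Re face is blocked by the diphenyl(silyloxy)methyl group, so that 2 is attacked from the Si face and C9 is formed with S configuration.

Step 2
Reactants: 3 (2S)-5-oxo-2-(prop-2-en-1-yl)hexanal
Product: 4 (4S)-4-(prop-2-en-1-yl)cyclohex-2-en-1-one
Conditions: LiOH (0.2 equiv), i-PrOH, rt
Reagents that add atoms: none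
Why: Intramolecular aldol condensation (Robinson-type closure) of the methyl ketone onto the aldehyde gives the conjugated enone, and C9 ends up γ to the ketone where the mild base no longer enolises it.

Step 3
Reactants: 4 (4S)-4-(prop-2-en-1-yl)cyclohex-2-en-1-one; 5 tert-butyl[(1-methoxyethenyl)oxy]dimethylsilane
Product: 6 methyl 2-[(1S,6S)-3-(tert-butyldimethylsilyloxy)-6-(prop-2-en-1-yl)cyclohex-2-en-1-yl]acetate
Conditions: t-BuMe2SiOTf (5 mol%), CH2Cl2, −78 °C
Reagents that add atoms: none
Why: Mukaiyama–Michael addition of the ketene silyl acetal occurs anti to the C9 allyl group and transfers the silyl group to oxygen, which fixes the enol ether regiochemistry needed for step 4 (the C8 stereocentre is erased there).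

Step 4
Reactants: 6 methyl 2-[(1S,6S)-3-(tert-butyldimethylsilyloxy)-6-(prop-2-en-1-yl)cyclohex-2-en-1-yl]acetate
Product: 7 methyl 2-[(6S)-3-oxo-6-(prop-2-en-1-yl)cyclohex-1-en-1-yl]acetate
Conditions: Pd(OAc)2 (1.05 equiv), MeCN, rt
Reagents that add atoms: none
Why: Saegusa–Ito oxidation, in which the palladium enolate loses H8 by β-hydride elimination, should regenerate the enone with C8 now carrying the acetate arm (C6, C7).

Step 5
Reactants: 7 methyl 2-[(6S)-3-oxo-6-(prop-2-en-1-yl)cyclohex-1-en-1-yl]acetate; 8 tributyl(propa-1,2-dien-1-yl)stannane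
Product: 9 methyl 2-[(1R,2S)-5-oxo-2-(prop-2-en-1-yl)-1-(prop-2-yn-1-yl)cyclohexyl]acetate
Conditions: TiCl4 (1.1 equiv), CH2Cl2, −78 °C; aq. NaHCO3
Reagents that add atoms: none
Why: Lewis-acid-promoted conjugate propargylation (SE2' attack of the allenylstannane on the TiCl4-activated enone, a Sakurai-type addition) should occur anti to the C9 allyl group, setting quaternary C8 with C15 cis to H9 and C6 cis to C10.

Step 6
Reactants: 9 methyl 2-[(1R,2S)-5-oxo-2-(prop-2-en-1-yl)-1-(prop-2-yn-1-yl)cyclohexyl]acetate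
Product: 11 methyl 2-[(1R,2S)-2-(2,2-dimethoxyethyl)-5-oxo-1-(prop-2-yn-1-yl)cyclohexyl]acetate, via keto aldehyde 10 (not isolated)
Conditions: O3, CH2Cl2/MeOH, −78 °C; Me2S; then HC(OMe)3, CeCl3·7H2O (10 mol%), MeOH, rt
Reagents that add atoms: ozone [O-][O+]=O (oxygen of 10); trimethyl orthoformate COC(OC)OC
Why: Ozonolysis cleaves the terminal alkene far faster than the terminal alkyne to give the C5 aldehyde, and CeCl3-catalysed acetalisation (Luche–Gemal conditions) protects this aldehyde but not the ketone needed in step 7.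

Step 7
Reactants: 11 methyl 2-[(1R,2S)-2-(2,2-dimethoxyethyl)-5-oxo-1-(prop-2-yn-1-yl)cyclohexyl]acetate
Product: 12 methyl 2-[2-(2,2-dimethoxyethyl)-5-hydroxy-6-methylidenebicyclo[3.2.1]octan-1-yl]acetate
Conditions: SmI2 (2.5 equiv), HMPA, t-BuOH, THF, 0 °C
Reagents that add atoms: none
Why: Ketyl–alkyne reductive cyclisation (5-exo-dig) joins C13 to C16, and because C15 is axial on C8 the bicyclo[3.2.1]octane can close in one sense only, which sets C13 together with the 13-hydroxyl and the 16-methylene.

Step 8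
Reactants: 12 methyl 2-[2-(2,2-dimethoxyethyl)-5-hydroxy-6-methylidenebicyclo[3.2.1]octan-1-yl]acetate
Product: 14 methyl 2-{2-[(1E)-1-(dimethylamino)-3-oxoprop-1-en-2-yl]-5-hydroxy-6-methylidenebicyclo[3.2.1]octan-1-yl}acetate, via hydroxy aldehyde 13 (not isolated)
Conditions: 1 M HCl, THF, rt; then t-BuOCH(NMe2)2, PhMe, 50 °C
Reagents that add atoms: water O; tert-butoxybis(dimethylamino)methane CN(C)C(OC(C)(C)C)N(C)C
Why: Acid hydrolysis frees the C5 aldehyde, whose α-methylene (C10) is the only position acidic enough to condense with the aminal ester (aminomethylenation), giving a vinylogous formamide that adds C20 at the aldehyde oxidation level.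

Step 9
Reactants: 14 methyl 2-{2-[(1E)-1-(dimethylamino)-3-oxoprop-1-en-2-yl]-5-hydroxy-6-methylidenebicyclo[3.2.1]octan-1-yl}acetate
Product: 16 tricyclic enal (methyl 13-hydroxy-20-oxo-1,2,3,4,18,19-hexanorgibberella-5(10),16-dien-7-oate with 6β-ester), via aldol adduct 15 (not isolated)
Conditions: LiN(i-Pr)2 (2.3 equiv), THF, −78 to 0 °C; then 1 M HCl, THF, rt
Reagents that add atoms: water O
Why: The C6 ester enolate adds intramolecularly to the formyl carbon C5 (5-exo-trig aldol addition, closing ring B), and acid then eliminates water and hydrolyses the iminium, a Stork–Danheiser-type transposition that delivers the C5=C10 enal; C6, α to the ester and γ to the enal, should settle as the exo (β) ester.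

Step 10
Reactants: 16 tricyclic enal
Product: 17 13-O-tert-butyldimethylsilyl ether of the tricyclic enal
Conditions: t-BuMe2SiOTf, 2,6-lutidine, CH2Cl2, −78 to 0 °C
Reagents that add atoms: tert-butyldimethylsilyl trifluoromethanesulfonate CC(C)(C)[Si](C)(C)OS(=O)(=O)C(F)(F)F
Why: Silylation of the tertiary bridgehead alcohol with a silyl triflate and a hindered pyridine base, needed because a free 13-hydroxy-16-ketone would later be open to α-ketol rearrangement.

Step 11
Reactants: 18 2,2,6-trimethyl-4H-1,3-dioxin-4-one; 19 2-(trimethylsilyl)ethanol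
Product: 20 2-(trimethylsilyl)ethyl 3-oxobutanoate
Conditions: xylene, 140 °C
Reagents that add atoms: none
Why: Thermal retro-Diels–Alder cleavage of the dioxinone releases acetylketene, which the alcohol traps as the β-keto ester (acetoacetylation).

Step 12
Reactants: 17 13-O-silyl tricyclic enal; 20 2-(trimethylsilyl)ethyl 3-oxobutanoate
Product: 22 trans-fused tetracyclic cyclohexenone β-keto ester (C3=O and C2=C20), via Michael adduct 21 (not isolated)
Conditions: 1,8-diazabicyclo[5.4.0]undec-7-ene (20 mol%), THF, 0 °C to rt; then pyrrolidine (30 mol%), AcOH (30 mol%), PhMe, 60 °C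
Reagents that add atoms: none
Why: Robinson-type annulation in which the β-keto ester adds to C5 (Michael addition) anti to the neighbouring 6β-ester, setting H5 β, and amine-catalysed aldol condensation of the methyl ketone (C2) onto C20 closes the cyclohexenone, whose γ-carbon C10 should equilibrate to the trans fusion in which all ring B substituents alternate.

Step 13
Reactants: 22 trans-fused tetracyclic cyclohexenone β-keto ester
Product: 23 allylic alcohol (hydroxyl at C3 on the α face)
Conditions: NaBH4, CeCl3·7H2O, MeOH, −78 °C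
Reagents that add atoms: none
Why: Luche 1,2-reduction with axial hydride attack on the β face of the trans-fused cyclohexenone should place the hydroxyl equatorial on the α face (H3 β), the C3 configuration needed for chirality transfer in step 18; the C4 epimers converge in step 14.

Step 14
Reactants: 23 allylic alcohol
Product: 24 C4-methylated allylic alcohol (4β-methyl and 4α-ester)
Conditions: LiN(i-Pr)2 (2.3 equiv), THF, −78 to −30 °C; MeI, DMPU, −78 to −20 °C
Reagents that add atoms: iodomethane CI
Why: Fráter–Seebach alkylation of the β-hydroxy ester dianion, in which the chelated exocyclic enolate is methylated anti to the C3 alkoxide and from the equatorial direction, giving 4β-methyl and the axial 4α-ester; a C6 enolate, if formed at all, is too hindered to be alkylated.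

Step 15
Reactants: 24 C4-methylated allylic alcohol
Product: 25 lactol aldehyde with 16-ketone
Conditions: O3, CH2Cl2, −78 °C; then PPh3, −78 °C to rt
Reagents that add atoms: ozone [O-][O+]=O
Why: Ozonolysis cleaves the C2=C20 alkene and the 16-methylene in one operation, unveiling the 16-ketone, while the C3 hydroxyl captures the new C20 aldehyde as a six-membered lactol and leaves only the C2 aldehyde free.

Step 16
Reactants: 25 lactol aldehyde with 16-ketone
Product: 26 3-vinyl lactol
Conditions: Ph3PCH3Br (2.2 equiv), KN(SiMe3)2 (2.1 equiv), THF, −78 to −20 °C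
Reagents that add atoms: methyltriphenylphosphonium bromide C[P+](c1ccccc1)(c1ccccc1)c1ccccc1.[Br-]
Why: Wittig methylenation at low temperature should pick the free α-alkoxy aldehyde over the lactol (held as its alkoxide) and over the hindered α-silyloxy ketone, installing C1 without touching the C3 stereocentre.

Step 17
Reactants: 26 3-vinyl lactol
Product: 28 2-vinyl-3,4-dihydro-2H-pyran fused to rings B, C and D, via lactol mesylate 27 (not isolated)
Conditions: MsCl, Et3N, THF, 0 to 60 °C
Reagents that add atoms: methanesulfonyl chloride CS(Cl)(=O)=O (mesyl group of 27 only)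
Why: Mesylation of the lactol and loss of methanesulfonate through the oxocarbenium ion removes H10, the only β-hydrogen, to give the cyclic enol ether (standard lactol-to-dihydropyran dehydration), which also erases the C10 stereocentre.

Step 18
Reactants: 28 2-vinyl-3,4-dihydro-2H-pyran fused to rings B, C and D
Product: 29 ring A aldehyde (C20 formyl on quaternary C10, C2=C3 alkene, 16-ketone)
Conditions: PhMe (0.01 M), N,O-bis(trimethylsilyl)acetamide (5 mol%), sealed base-washed tube, 190 °C
Reagents that add atoms: none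
Why: Concerted [3,3]-sigmatropic (Claisen) shift of the allyl vinyl ether C10=C20–O–C3–C2=C1, in which the C3–O bond breaks while C1 bonds to C10, so that the ring oxygen becomes the C20 aldehyde oxygen and the alkene moves to C2–C3. The closest known reaction type is the thermal rearrangement of 2-alkenyl-3,4-dihydro-2H-pyrans to cyclohex-3-ene-1-carbaldehydes. Ring A closes as a six-membered carbocycle through a boat-shaped six-atom array (C1, C2, C3, O, C20, C10) braced by the C4–C5 bridge, an intramolecular exchange of the oxacycle for a carbocycle of the same size. The single new stereocentre, C10, is set by suprafacial chirality transfer from C3: the vinyl group stands on the pyran face syn to H5, so C1 arrives on that face and C20 ends anti to H5 (trans fusion of rings A and B). The step needs this facial fidelity and freedom from acid; the rigid bicyclic tether, which allows no chair alternative, secures the first, and base-washed glass with a silylating acid scavenger protects the enol ether. The gain of a C=O bond makes the shift irreversible.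

Step 19
Reactants: 29 ring A aldehyde
Product: 30 C20 dimethyl acetal
Conditions: HC(OMe)3, pyridinium p-toluenesulfonate, MeOH, 40 °C
Reagents that add atoms: trimethyl orthoformate COC(OC)OC
Why: Acid-catalysed acetalisation with orthoformate as water scavenger masks the aldehyde, which should react far faster than the hindered α-silyloxy ketone, so that the later ylide meets only the ketone.

Step 20
Reactants: 30 C20 dimethyl acetal
Product: 31 2β,3β-epoxide
Conditions: 3-chloroperbenzoic acid, NaHCO3, CH2Cl2, 0 °C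
Reagents that add atoms: 3-chloroperbenzoic acid OOC(=O)c1cccc(Cl)c1
Why: Prilezhaev epoxidation of the only alkene present, on the β face because the α face of ring A is screened by the axial C19 ester and the axial C20 acetal.

Step 21
Reactants: 31 2β,3β-epoxide
Product: 32 16-methylene 2β,3β-epoxide
Conditions: Ph3PCH3Br, KOt-Bu, THF, rt to 50 °C
Reagents that add atoms: methyltriphenylphosphonium bromide C[P+](c1ccccc1)(c1ccccc1)c1ccccc1.[Br-]
Why: Wittig methylenation of the 16-ketone with excess ylide restores C17 before any free hydroxyl is present; esters, acetal and the hindered epoxide should not react with the ylide.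

Step 22
Reactants: 32 16-methylene 2β,3β-epoxide
Product: 33 2α-phenylselanyl 3β-alcohol
Conditions: PhSeH, Cs2CO3 (0.5 equiv), DMF, 60 °C
Reagents that add atoms: benzeneselenol [SeH]c1ccccc1
Why: The soft selenolate opens the epoxide by SN2 attack at C2 (C3 is neopentyl) from the α face, the trans-diaxial (Fürst–Plattner) mode, which leaves the axial 3β-hydroxyl with retention at C3.

Step 23
Reactants: 33 2α-phenylselanyl 3β-alcohol
Product: 34 3β-alcohol (C20 acetal, 16-methylene)
Conditions: Bu3SnH, azobis(isobutyronitrile), PhMe, 80 °C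
Reagents that add atoms: none
Why: Radical deselenation (homolysis of the C–Se bond and hydrogen transfer from the stannane) removes the C2 substituent without affecting the alkene, esters or acetal.

Step 24
Reactants: 34 3β-alcohol
Product: 35 7-carboxylic acid
Conditions: LiOH, THF/H2O, 40 °C; then 1 M HCl to pH 4
Reagents that add atoms: lithium hydroxide [Li+].[OH-]
Why: Saponification removes the secondary C7 methyl ester, whereas the C19 ester on quaternary C4 and the acetal resist hydroxide, and C6 stays in its more stable β configuration.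

Step 25
Reactants: 35 7-carboxylic acid
Product: 37 target CNP0236431.1, via acetal diacid 36 (not isolated)
Conditions: Bu4NF (5 equiv), THF, 40 °C; then 1 M HCl, THF/H2O, rt
Reagents that add atoms: water O
Why: Fluoride cleaves the 2-(trimethylsilyl)ethyl ester by β-elimination and the silyl ether by Si–F bond formation, and dilute acid then hydrolyses the dimethyl acetal, assisted by the neighbouring C19 acid, under conditions too mild to disturb the 13-hydroxy-16-ene.

Compound list

1 | pent-4-enal | C=CCCC=O | starting material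
2 | but-3-en-2-one (methyl vinyl ketone) | CC(=O)C=C | starting material
3 | (2S)-5-oxo-2-(prop-2-en-1-yl)hexanal | CC(=O)CC[C@H](C=O)CC=C | intermediate
4 | (4S)-4-(prop-2-en-1-yl)cyclohex-2-en-1-one | C1=CC(=O)CC[C@H]1CC=C | intermediate
5 | tert-butyl[(1-methoxyethenyl)oxy]dimethylsilane | C=C(OC)O[Si](C)(C)C(C)(C)C | starting material
6 | methyl 2-[(1S,6S)-3-(tert-butyldimethylsilyloxy)-6-(prop-2-en-1-yl)cyclohex-2-en-1-yl]acetate (trans) | COC(=O)C[C@@H]1C=C(O[Si](C)(C)C(C)(C)C)CC[C@H]1CC=C | intermediate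
7 | methyl 2-[(6S)-3-oxo-6-(prop-2-en-1-yl)cyclohex-1-en-1-yl]acetate | COC(=O)CC1=CC(=O)CC[C@H]1CC=C | intermediate
8 | tributyl(propa-1,2-dien-1-yl)stannane | C=C=C[Sn](CCCC)(CCCC)CCCC | starting material
9 | methyl 2-[(1R,2S)-5-oxo-2-(prop-2-en-1-yl)-1-(prop-2-yn-1-yl)cyclohexyl]acetate | C#CC[C@]1(CC(=O)OC)CC(=O)CC[C@H]1CC=C | intermediate
10 | methyl 2-[(1R,2S)-5-oxo-2-(2-oxoethyl)-1-(prop-2-yn-1-yl)cyclohexyl]acetate (not isolated) | C#CC[C@]1(CC(=O)OC)CC(=O)CC[C@H]1CC=O | intermediate
11 | methyl 2-[(1R,2S)-2-(2,2-dimethoxyethyl)-5-oxo-1-(prop-2-yn-1-yl)cyclohexyl]acetate | C#CC[C@]1(CC(=O)OC)CC(=O)CC[C@H]1CC(OC)OC | intermediate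
12 | methyl 2-[2-(2,2-dimethoxyethyl)-5-hydroxy-6-methylidenebicyclo[3.2.1]octan-1-yl]acetate (C8, C9, C13 configured as in the target) | C=C1C[C@]2(CC(=O)OC)C[C@@]1(O)CC[C@H]2CC(OC)OC | intermediate
13 | methyl 2-[5-hydroxy-6-methylidene-2-(2-oxoethyl)bicyclo[3.2.1]octan-1-yl]acetate (not isolated) | C=C1C[C@]2(CC(=O)OC)C[C@@]1(O)CC[C@H]2CC=O | intermediate
14 | methyl 2-{2-[(1E)-1-(dimethylamino)-3-oxoprop-1-en-2-yl]-5-hydroxy-6-methylidenebicyclo[3.2.1]octan-1-yl}acetate | C=C1C[C@]2(CC(=O)OC)C[C@@]1(O)CC[C@H]2/C(C=O)=C\N(C)C | intermediate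
15 | aldol adduct: ring B closed, C5 carbinol (epimers), C10 dimethylaminomethylidene, 6β-CO2Me, 13-OH, 16-methylene (not isolated) | C=C1C[C@]23C[C@@]1(O)CC[C@H]2C(=CN(C)C)C(O)[C@@H]3C(=O)OC | intermediate
16 | tricyclic enal: methyl 13-hydroxy-20-oxo-1,2,3,4,18,19-hexanorgibberella-5(10),16-dien-7-oate, 6β-ester (rings B, C, D; CHO on C10) | C=C1C[C@]23C[C@@]1(O)CC[C@H]2C(C=O)=C[C@@H]3C(=O)OC | intermediate
17 | 13-O-tert-butyldimethylsilyl ether of 16 | C=C1C[C@]23C[C@@]1(O[Si](C)(C)C(C)(C)C)CC[C@H]2C(C=O)=C[C@@H]3C(=O)OC | intermediate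
18 | 2,2,6-trimethyl-4H-1,3-dioxin-4-one | CC1=CC(=O)OC(C)(C)O1 | starting material
19 | 2-(trimethylsilyl)ethanol | C[Si](C)(C)CCO | starting material
20 | 2-(trimethylsilyl)ethyl 3-oxobutanoate | CC(=O)CC(=O)OCC[Si](C)(C)C | intermediate
21 | Michael adduct: C5 bears CH(COCH3)CO2CH2CH2SiMe3 (H5 β), C10 bears CHO; C4 and C10 epimers (not isolated) | C=C1C[C@]23C[C@@]1(O[Si](C)(C)C(C)(C)C)CC[C@H]2C(C=O)[C@@H](C(C(C)=O)C(=O)OCC[Si](C)(C)C)[C@@H]3C(=O)OC | intermediate
22 | trans-fused enone: ring B fused at C5–C10 to a cyclohex-2-enone made of C10, C20, C2, C3, C4, C5 (C3=O, C2=C20, CO2CH2CH2SiMe3 on C4, drawn 4β and configurationally labile; H5 β, H10 α; 6β-CO2Me; 13-OTBS; 16-methylene) | C=C1C[C@]23C[C@@]1(O[Si](C)(C)C(C)(C)C)CC[C@H]2[C@@H]1C=CC(=O)[C@H](C(=O)OCC[Si](C)(C)C)[C@H]1[C@@H]3C(=O)OC | intermediate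
23 | allylic alcohol from 22: C3 hydroxyl on the α face (H3 β), C4 ester drawn 4β (epimers converge) | C=C1C[C@]23C[C@@]1(O[Si](C)(C)C(C)(C)C)CC[C@H]2[C@@H]1C=C[C@@H](O)[C@H](C(=O)OCC[Si](C)(C)C)[C@H]1[C@@H]3C(=O)OC | intermediate
24 | C4-methylated allylic alcohol: 4β-methyl, 4α-CO2CH2CH2SiMe3, C3 hydroxyl α | C=C1C[C@]23C[C@@]1(O[Si](C)(C)C(C)(C)C)CC[C@H]2[C@@H]1C=C[C@@H](O)[C@@](C)(C(=O)OCC[Si](C)(C)C)[C@H]1[C@@H]3C(=O)OC | intermediate
25 | lactol aldehyde: tetrahydropyran O–C20H(OH)–C10–C5–C4–C3 (anomers) with CHO (C2) on C3, 16-ketone, 13-OTBS | O=C1C[C@]23C[C@@]1(O[Si](C)(C)C(C)(C)C)CC[C@H]2[C@@H]1C(O)O[C@H](C=O)[C@@](C)(C(=O)OCC[Si](C)(C)C)[C@H]1[C@@H]3C(=O)OC | intermediate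
26 | 3-vinyl lactol (anomers) | O=C1C[C@]23C[C@@]1(O[Si](C)(C)C(C)(C)C)CC[C@H]2[C@@H]1C(O)O[C@H](C=C)[C@@](C)(C(=O)OCC[Si](C)(C)C)[C@H]1[C@@H]3C(=O)OC | intermediate
27 | lactol mesylate of 26 (not isolated) | O=C1C[C@]23C[C@@]1(O[Si](C)(C)C(C)(C)C)CC[C@H]2[C@@H]1C(OS(C)(=O)=O)O[C@H](C=C)[C@@](C)(C(=O)OCC[Si](C)(C)C)[C@H]1[C@@H]3C(=O)OC | intermediate
28 | Claisen substrate: 2-vinyl-3,4-dihydro-2H-pyran (enol ether C10=C20–O–C3; 3β-vinyl, 4β-methyl, 4α-CO2CH2CH2SiMe3, H5 β, 6β-CO2Me) fused to rings B, C, D; 13-OTBS; 16-ketone | O=C1C[C@]23C[C@@]1(O[Si](C)(C)C(C)(C)C)CC[C@H]2C1=CO[C@H](C=C)[C@@](C)(C(=O)OCC[Si](C)(C)C)[C@H]1[C@@H]3C(=O)OC | intermediate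
29 | Claisen product: 7-methyl 19-[2-(trimethylsilyl)ethyl] 13-(tert-butyldimethylsilyloxy)-16,20-dioxo-17-norgibberell-2-ene-7,19-dioate (C20 formyl on C10, C2=C3) | O=C1C[C@]23C[C@@]1(O[Si](C)(C)C(C)(C)C)CC[C@H]2[C@]1(C=O)CC=C[C@@](C)(C(=O)OCC[Si](C)(C)C)[C@H]1[C@@H]3C(=O)OC | intermediate
30 | C20 dimethyl acetal of 29 | O=C1C[C@]23C[C@@]1(O[Si](C)(C)C(C)(C)C)CC[C@H]2[C@]1(C(OC)OC)CC=C[C@@](C)(C(=O)OCC[Si](C)(C)C)[C@H]1[C@@H]3C(=O)OC | intermediate
31 | 2β,3β-epoxide of 30 | O=C1C[C@]23C[C@@]1(O[Si](C)(C)C(C)(C)C)CC[C@H]2[C@]1(C(OC)OC)C[C@@H]4O[C@@H]4[C@@](C)(C(=O)OCC[Si](C)(C)C)[C@H]1[C@@H]3C(=O)OC | intermediate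
32 | 16-methylene 2β,3β-epoxide | C=C1C[C@]23C[C@@]1(O[Si](C)(C)C(C)(C)C)CC[C@H]2[C@]1(C(OC)OC)C[C@@H]4O[C@@H]4[C@@](C)(C(=O)OCC[Si](C)(C)C)[C@H]1[C@@H]3C(=O)OC | intermediate
33 | 2α-phenylselanyl 3β-alcohol | C=C1C[C@]23C[C@@]1(O[Si](C)(C)C(C)(C)C)CC[C@H]2[C@]1(C(OC)OC)C[C@@H]([Se]c4ccccc4)[C@H](O)[C@@](C)(C(=O)OCC[Si](C)(C)C)[C@H]1[C@@H]3C(=O)OC | intermediate
34 | 3β-alcohol: 7-methyl 19-[2-(trimethylsilyl)ethyl] ester, C20 dimethyl acetal, 13-OTBS, 16-methylene | C=C1C[C@]23C[C@@]1(O[Si](C)(C)C(C)(C)C)CC[C@H]2[C@]1(C(OC)OC)CC[C@H](O)[C@@](C)(C(=O)OCC[Si](C)(C)C)[C@H]1[C@@H]3C(=O)OC | intermediate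
35 | 7-carboxylic acid of 34 | C=C1C[C@]23C[C@@]1(O[Si](C)(C)C(C)(C)C)CC[C@H]2[C@]1(C(OC)OC)CC[C@H](O)[C@@](C)(C(=O)OCC[Si](C)(C)C)[C@H]1[C@@H]3C(=O)O | intermediate
36 | 7,19-diacid with free 3β- and 13-hydroxyls and C20 dimethyl acetal (not isolated) | C=C1C[C@]23C[C@@]1(O)CC[C@H]2[C@]1(C(OC)OC)CC[C@H](O)[C@@](C)(C(=O)O)[C@H]1[C@@H]3C(=O)O | intermediate
37 | CNP0236431.1: 3β,13-dihydroxy-20-oxogibberell-16-ene-7,19-dioic acid | C=C1C[C@]23C[C@@]1(O)CC[C@H]2[C@]1(C=O)CC[C@H](O)[C@@](C)(C(=O)O)[C@H]1[C@@H]3C(=O)O | target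

Total step count: 25. Longest linear sequence: 24 steps (steps 1–10 and 12–25; step 11 prepares the acetoacetate fragment).

Steps most likely to fail

Step 18. The enol ether may be protonated by traces of acid and hydrolyse or oligomerise before the boat transition state is reached, or heterolysis of the allylic C3–O bond with elimination may outrun the crowded C1–C10 bond formation.

Step 5. Addition to the β,β-disubstituted enone may be slow, so that 1,2-addition or protodestannylation of the stannane competes and facial selectivity erodes. The fallback carries the three-carbon unit as a more robust allylsilane and forms the alkyne afterwards; it sets out from 7 and returns at 9. Sakurai addition of (2-bromoprop-2-en-1-yl)trimethylsilane with TiCl4 in CH2Cl2 at −78 °C should give methyl 2-[(1R,2S)-1-(2-bromoprop-2-en-1-yl)-5-oxo-2-(prop-2-en-1-yl)cyclohexyl]acetate F1, again anti to the C9 allyl group. Dehydrobromination of the vinyl bromide with Bu4NF trihydrate in DMF at 60 °C should give 9.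

Step 14. The β-alkoxide of the dianion may fragment by retro-aldol cleavage, or methylation may occur on oxygen. The fallback replaces the chelated dianion by a mono-enolate of the O-protected ester under steric control; it sets out from 23 and returns at 24. Et3SiOTf and 2,6-lutidine give the 3-O-triethylsilyl ether F2. KN(SiMe3)2 and MeI in THF/DMPU at −78 °C should methylate the exocyclic enolate from the equatorial β direction, anti to the silyloxy group, to give the 4β-methyl silyl ether F3. Pyridinium p-toluenesulfonate in MeOH removes the secondary triethylsilyl group, leaving the tertiary silyl ether, to give 24.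

Further compounds

F1 | step 5 | methyl 2-[(1R,2S)-1-(2-bromoprop-2-en-1-yl)-5-oxo-2-(prop-2-en-1-yl)cyclohexyl]acetate | C=C(Br)C[C@]1(CC(=O)OC)CC(=O)CC[C@H]1CC=C
F2 | step 14 | 3-O-triethylsilyl ether of 23 | C=C1C[C@]23C[C@@]1(O[Si](C)(C)C(C)(C)C)CC[C@H]2[C@@H]1C=C[C@@H](O[Si](CC)(CC)CC)[C@H](C(=O)OCC[Si](C)(C)C)[C@H]1[C@@H]3C(=O)OC
F3 | step 14 | 3-O-triethylsilyl ether of 24 | C=C1C[C@]23C[C@@]1(O[Si](C)(C)C(C)(C)C)CC[C@H]2[C@@H]1C=C[C@@H](O[Si](CC)(CC)CC)[C@@](C)(C(=O)OCC[Si](C)(C)C)[C@H]1[C@@H]3C(=O)OC
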